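## Retrosynthetic overview
1. The C3–O acyl bond is made last. The target comes from trans-(2R,3S)-3-hydroxy-6-hydroxytremetone and (Z)-4-acetoxy-2-methylbut-2-enoic acid, whose Z-alkene is inherited from the ring of 3-methylfuran-2(5H)-one.
2. The O1–C2 bond is the only ring closure. The acidic para-acyl phenol oxygen opens a side-chain epoxide, as in the presumed biogenesis of tremetone/toxol benzofurans. Here this happens on the dehydroprenyl (dienyl) side chain, so an anti 5-endo opening of an (S,S)-vinyl epoxide delivers C2, C3, the 3-OH and the isopropenyl group in one event.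
3. The epoxide comes from the (E)-dienyl-resacetophenone by reagent-controlled chiral dioxirane epoxidation, run in the same flask as the ring closure.
4. The diene comes from 5-bromoresacetophenone and an (E)-dienylboronate (Suzuki). The boronate comes from 2-methylbut-1-en-3-yne and pinacolborane.
5. Ring order: the benzene ring is bought, the dihydrofuran ring is formed in step 3, and no other ring is made.

Assumption: 1-(5-bromo-2,4-dihydroxyphenyl)ethan-1-one, 3-methylfuran-2(5H)-one and the L-fructose-derived Shi ketone are bought as catalogue items.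

## Route

**Step 1**
Reactants: 1 2-methylbut-1-en-3-yne; 2 pinacolborane
Product: 3 4,4,5,5-tetramethyl-2-[(1E)-3-methylbuta-1,3-dien-1-yl]-1,3,2-dioxaborolane
Conditions: Cp2ZrHCl (5 mol %), Et3N (10 mol %), neat, sealed tube, 40 °C, 16 h
Reagents that add atoms: none
Why: Zirconocene-hydride-catalysed alkyne hydroboration adds H–B syn and anti-Markovnikov to the terminal alkyne, so only the E-alkenylboronate forms and the 1,1-disubstituted alkene is left alone.

**Step 2**
Reactants: 3 4,4,5,5-tetramethyl-2-[(1E)-3-methylbuta-1,3-dien-1-yl]-1,3,2-dioxaborolane; 4 1-(5-bromo-2,4-dihydroxyphenyl)ethan-1-one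
Product: 5 1-{2,4-dihydroxy-5-[(1E)-3-methylbuta-1,3-dien-1-yl]phenyl}ethan-1-one
Conditions: Pd(OAc)2 (3 mol %), SPhos (6 mol %), K3PO4 (4 equiv), degassed dioxane–H2O (5:1), 70 °C; work-up at pH 6, Et3N-washed silica
Reagents that add atoms: none
Why: Suzuki–Miyaura coupling transfers the alkenyl group with retention of E geometry, the electron-rich biarylphosphine allows oxidative addition into the phenoxide-rich bromide, and the basic medium keeps the acid-labile dienylphenol from closing to the chromene.

**Step 3**
Reactants: 5 1-{2,4-dihydroxy-5-[(1E)-3-methylbuta-1,3-dien-1-yl]phenyl}ethan-1-one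
Product: 7 1-[(2R,3S)-3,6-dihydroxy-2-(prop-1-en-2-yl)-2,3-dihydro-1-benzofuran-5-yl]ethan-1-one, via (S,S)-vinyl epoxide 6 (not isolated)
Conditions: 1,2:4,5-di-O-isopropylidene-β-L-erythro-2,3-hexodiulo-2,6-pyranose (30 mol %), KHSO5 (1.3 equiv, as 2KHSO5·KHSO4·K2SO4) and K2CO3 added in parallel over 2 h, Bu4NHSO4 (5 mol %), MeCN–CH2(OMe)2 / aq Na2B4O7–Na2EDTA (pH 10.5), −5 °C; then 23 °C, 2 h; NH4Cl to pH 7
Reagents that add atoms: potassium peroxymonosulfate KHSO5, [K+].[O-]S(=O)(=O)OO
Why: Proposed new method: Shi-type chiral dioxirane epoxidation is known to turn conjugated dienes into vinyl epoxides at the trans-disubstituted, more electron-rich alkene (spiro transition state; the D-ketone gives R,R from trans-β-methylstyrene, so the L-ketone gives S,S here), and at pH 10.5 the C4-OH (pKa about 8) is a phenoxide that opens the oxirane in situ at the allylically activated C–O bond by anti 5-endo attack (4-exo attack at the benzylic carbon is too strained), which keeps the benzylic C–O bond as C3 (S) and inverts the allylic carbon to C2 (R), i.e. trans; the closest known reaction types are the base- or fluoride-triggered cyclisation of 2-(oxiran-2-yl)phenols to 2,3-dihydrobenzofuran-3-ols and the endo-selective opening of vinyl epoxides by tethered hydroxyl groups, and the new element is the unprotected phenoxide in the oxidation flask.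

**Step 4**
Reactants: 8 3-methylfuran-2(5H)-one
Product: 11 4-methoxybenzyl (2Z)-4-(acetyloxy)-2-methylbut-2-enoate, via potassium hydroxy-enoate 9 (not isolated), via PMB hydroxy ester 10 (not isolated)
Conditions: KOH (1.0 equiv), H2O–MeOH, 0 → 23 °C, evaporate; 4-MeOC6H4CH2Cl, NaI (10 mol %), DMF, 23 °C; then Ac2O, pyridine, DMAP (5 mol %), 0 °C
Reagents that add atoms: potassium hydroxide, [K+].[OH-]; 4-methoxybenzyl chloride, COc1ccc(CCl)cc1; acetic anhydride, CC(=O)OC(C)=O
Why: Lactone saponification, SN2 O-alkylation of the carboxylate and acetylation of the freed primary alcohol never touch the C=C bond, so the Z geometry is inherited from the ring, and capping the carboxylate before Ac2O is added shuts off the mixed-anhydride path back to the lactone.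

**Step 5**
Reactants: 11 4-methoxybenzyl (2Z)-4-(acetyloxy)-2-methylbut-2-enoate
Product: 12 (2Z)-4-(acetyloxy)-2-methylbut-2-enoic acid
Conditions: TFA–CH2Cl2 (1:4), anisole (3 equiv), 0 °C, 45 min
Reagents that add atoms: none
Why: SN1 acidolysis of the 4-methoxybenzyl ester releases a stabilised benzyl cation that anisole traps (Friedel–Crafts alkylation), under conditions that leave the primary acetate and the Z-alkene alone.

**Step 6**
Reactants: 12 (2Z)-4-(acetyloxy)-2-methylbut-2-enoic acid; 7 1-[(2R,3S)-3,6-dihydroxy-2-(prop-1-en-2-yl)-2,3-dihydro-1-benzofuran-5-yl]ethan-1-one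
Product: 14 (2R,3S)-5-acetyl-6-hydroxy-2-(prop-1-en-2-yl)-2,3-dihydro-1-benzofuran-3-yl (2Z)-4-(acetyloxy)-2-methylbut-2-enoate, via acid chloride 13 (not isolated)
Conditions: 12 (1.4 equiv), Me2C=C(Cl)NMe2 (1.3 equiv), CH2Cl2, 0 °C, 30 min; then 7, 2,6-lutidine (3 equiv), CH2Cl2, −20 → 10 °C
Reagents that add atoms: none
Why: Acyl chloride esterification (neutral Ghosez chlorination, then a non-nucleophilic base) offers no nucleophilic catalyst or strong base for Z→E isomerisation by conjugate addition–elimination or for elimination to the benzofuran, leaves the C3–O bond intact (retention), and spares the C6 phenol because it is hydrogen-bonded to the acetyl group.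

## Compound list
1 | 2-methylbut-1-en-3-yne | C=C(C)C#C | starting material
2 | pinacolborane (4,4,5,5-tetramethyl-1,3,2-dioxaborolane) | B1OC(C)(C)C(C)(C)O1 | starting material
3 | 4,4,5,5-tetramethyl-2-[(1E)-3-methylbuta-1,3-dien-1-yl]-1,3,2-dioxaborolane | C=C(C)/C=C/B1OC(C)(C)C(C)(C)O1 | intermediate
4 | 1-(5-bromo-2,4-dihydroxyphenyl)ethan-1-one | CC(=O)c1cc(Br)c(O)cc1O | starting material
5 | 1-{2,4-dihydroxy-5-[(1E)-3-methylbuta-1,3-dien-1-yl]phenyl}ethan-1-one | CC(=O)c1cc(/C=C/C(C)=C)c(O)cc1O | intermediate
6 | 1-{2,4-dihydroxy-5-[(2S,3S)-3-(prop-1-en-2-yl)oxiran-2-yl]phenyl}ethan-1-one (trans epoxide, present as its phenoxide) | CC(=O)c1cc([C@@H]2O[C@H]2C(C)=C)c(O)cc1O | intermediate (not isolated)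
7 | 1-[(2R,3S)-3,6-dihydroxy-2-(prop-1-en-2-yl)-2,3-dihydro-1-benzofuran-5-yl]ethan-1-one (2,3-trans) | C=C(C)[C@H]1Oc2cc(O)c(C(C)=O)cc2[C@@H]1O | intermediate
8 | 3-methylfuran-2(5H)-one | CC1=CCOC1=O | starting material
9 | potassium (2Z)-4-hydroxy-2-methylbut-2-enoate | [K+].[O-]C(=O)/C(C)=C\CO | intermediate (not isolated)
10 | 4-methoxybenzyl (2Z)-4-hydroxy-2-methylbut-2-enoate | COc1ccc(COC(=O)/C(C)=C\CO)cc1 | intermediate (not isolated)
11 | 4-methoxybenzyl (2Z)-4-(acetyloxy)-2-methylbut-2-enoate | COc1ccc(COC(=O)/C(C)=C\COC(C)=O)cc1 | intermediate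
12 | (2Z)-4-(acetyloxy)-2-methylbut-2-enoic acid | OC(=O)/C(C)=C\COC(C)=O | intermediate
13 | (2Z)-4-(acetyloxy)-2-methylbut-2-enoyl chloride | O=C(Cl)/C(C)=C\COC(C)=O | intermediate (not isolated)
14 | (2R,3S)-5-acetyl-6-hydroxy-2-(prop-1-en-2-yl)-2,3-dihydro-1-benzofuran-3-yl (2Z)-4-(acetyloxy)-2-methylbut-2-enoate (CNP0273504.1) | C=C(C)[C@H]1Oc2cc(O)c(C(C)=O)cc2[C@@H]1OC(=O)/C(C)=C\COC(C)=O | target

## Step count and risks
Total step count: 6. Longest linear sequence: 4 (steps 1, 2, 3, 6). The acid branch is 3 steps (4, 5, 6).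

**Step 3 (highest risk).**
- The free phenoxide and its ketone may be attacked by peroxymonosulfate (Dakin-type cleavage).
- Epoxide 6 may open at the benzylic carbon through a quinone methide and be trapped by water.
- The 5-endo closure may be slow.

The fallback sets out from 5 and comes back at 7. It separates oxidation from ring closure by masking the nucleophile. Both phenols are silylated (TIPSOTf, 2,6-lutidine, CH2Cl2, 0 °C) to give 1-{5-[(1E)-3-methylbuta-1,3-dien-1-yl]-2,4-bis[(triisopropylsilyl)oxy]phenyl}ethan-1-one F1. This neutral, non-phenolic diene is epoxidised with the same L-fructose-derived ketone and KHSO5 to the isolable 1-{5-[(2S,3S)-3-(prop-1-en-2-yl)oxiran-2-yl]-2,4-bis[(triisopropylsilyl)oxy]phenyl}ethan-1-one F2. The phenoxide is then released in a separate, water-free operation (Bu4NF, THF, −20 → 23 °C), where it can only close onto the allylic carbon to give 7.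

**Step 6.**
- Acid chloride 13 can collapse to the butenolide with loss of acetyl chloride.
- It can isomerise to the E acyl chloride.
- The new benzylic ester, para to a phenol, can eliminate to the aromatic benzofuran.

The fallback sets out from 7 (with 12) and comes back at 14. It reverses the polarity, so the acid acts only as a nucleophile and its carbonyl is never activated. Under PPh3, DIAD and 12 (3 equiv) in toluene at −40 → 0 °C, the C3 oxyphosphonium ion ionises, helped by the para-OH and the ortho ring oxygen. This gives (2S)-5-acetyl-2-(prop-1-en-2-yl)-1-benzofuran-6(2H)-one F3, a para-quinone methide with the same spatial arrangement at C2. Acid 12 adds 1,6 to it from the face anti to the isopropenyl group and gives the trans ester 14. Any cis ester formed by direct displacement is removed by chromatography.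

**Step 4.**
- Hydroxy ester 10 may relactonise before it is acetylated.
- Salt 9 may isomerise in base.

The fallback sets out from 8 and comes back at 12. It replaces the carboxyl-protection logic with a redox route. Reduction with i-Bu2AlH (2.5 equiv, CH2Cl2, −78 → 0 °C) gives (2Z)-2-methylbut-2-ene-1,4-diol F4. Immobilised Candida antarctica lipase B with vinyl acetate in MTBE acetylates the less hindered hydroxyl, remote from the methyl group, and gives (2Z)-4-hydroxy-3-methylbut-2-en-1-yl acetate F5. TEMPO (cat.), NaClO2 and NaOCl (cat.) in MeCN–pH 6.7 phosphate buffer then take the remaining allylic alcohol straight to acid 12. Chlorite consumes the Z-enal as fast as it forms.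

## Further compounds
F1 | step 3 | 1-{5-[(1E)-3-methylbuta-1,3-dien-1-yl]-2,4-bis[(triisopropylsilyl)oxy]phenyl}ethan-1-one | CC(=O)c1cc(/C=C/C(C)=C)c(O[Si](C(C)C)(C(C)C)C(C)C)cc1O[Si](C(C)C)(C(C)C)C(C)C
F2 | step 3 | 1-{5-[(2S,3S)-3-(prop-1-en-2-yl)oxiran-2-yl]-2,4-bis[(triisopropylsilyl)oxy]phenyl}ethan-1-one | CC(=O)c1cc([C@@H]2O[C@H]2C(C)=C)c(O[Si](C(C)C)(C(C)C)C(C)C)cc1O[Si](C(C)C)(C(C)C)C(C)C
F3 | step 6 | (2S)-5-acetyl-2-(prop-1-en-2-yl)-1-benzofuran-6(2H)-one | C=C(C)[C@H]1OC2=CC(=O)C(C(C)=O)=CC2=C1
F4 | step 4 | (2Z)-2-methylbut-2-ene-1,4-diol | OC/C(C)=C\CO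
F5 | step 4 | (2Z)-4-hydroxy-3-methylbut-2-en-1-yl acetate | OC/C(C)=C\COC(C)=O
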